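X, the product made from substrate G with reagent J and catalysts L and D, rises and falls again in both runs made so far, so the task is to catch it.

| setting | dawn | winter | flask |
|---|---|---|---|
| G | 0.042 M | 0.042 M | 0.042 M |
| J | 1.3 equiv | 2 equiv | 0.900 equiv |
| L | 10 mol% | 10 mol% | 10 mol% |
| D | 5 mol% | 5 mol% | 5 mol% |
| remark | run made earlier | run made earlier |  |
| time |  |  | 4.0 h |

| run | time / h | X / % |
|---|---|---|
| dawn | 0.0667 | 2.8 |
| dawn | 0.133 | 6.7 |
| dawn | 0.333 | 10.1 |
| dawn | 0.667 | 5.3 |
| dawn | 1.33 | 0.8 |
| dawn | 3.00 | 0 |
| winter | 0.0667 | 3.2 |
| winter | 0.133 | 8.1 |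
| winter | 0.333 | 10.1 |
| winter | 0.667 | 4.7 |
| winter | 1.33 | 1.2 |
| winter | 3.00 | 0.1 |

(scatter of a reading: 0.3 percentage points)

* the moment within 4.0 h at which there is most X
* the amount of X, in percent of the G charged, at that time
* the first time at which X reaches 5.8%, in the same percent



First, does X keep? Between 0.667 h and 1.33 h the dawn run falls from 5.3% to 0.8%. Read as d[X]/dt = −k[X], this rate integrates to an exponential, and the two readings give a fall half-life, the time in which the tail of X halves, of 0.243 h. This is a reading, and it carries the scatter on that small last value. It is much shorter than the 4.0 h allowed, so in this flask you should look early.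

Then, does J move the peak? At 0.333 h the dawn and winter runs read 10.1% and 10.1%, but at 0.133 h they read 6.7% and 8.1%, a gap of 1.4 percentage points against a scatter of 0.3 points on each reading. So with J up by a factor of 1.54, the early reading goes up by a factor of 1.21, and the one equal pair does not show that J leaves the peak alone.

Last, can 0.900 equiv of J carry the flask to its peak? My own reckoning takes the tail as the clock of G. By 0.333 h that clock has used 61.3% of G, and this charge of J still covers that. I therefore expect the peak near the same time, a little lower.

The forecast gives 9.8% at 0.3 h, and 0.135 h for the level asked, with the warning “Limiting J adds uncertainty, because it could cap conversion”.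

The flask gives 8.22% at 0.273 h, and reaches the level at 0.128 h.

    D + E ⇌ Z (K = 540 M⁻¹, k = 1.80 M⁻¹ s⁻¹)
    G + L → L + E (k = 0.210 M⁻¹ s⁻¹)
    J + Z → D + X (k = 0.500 M⁻¹ s⁻¹)
    X → Q (k = 0.00420 s⁻¹)

At 0.273 h the flask still holds 67.1% of its J. The step from X to Q holds X down: without it the highest X in this flask is 90.0%, not 8.22%. X's own half-life by that step, 2.8 min, is shorter than 0.243 h, so 0.243 h reads as the clock of G, pseudo-first-order with L at 100%. At 2.00 h that clock gives 0.333% of G, and the flask holds 0.175%. For the neighbour flask with 0.230 equiv of J, the clock gives 0.00111% at 4.00 h; that flask holds 0% of G, with 72.3% standing as E.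

Readings and results were generated by integration on assumed constants; the scatter is artificial.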